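Ring C is cut at the O1–C8a aryl ether bond, then the open chain is cut at C2–C3 and C3–OMe together. This leaves a ring A diazoketone, methanol and a ring B aldehyde, with the two ring B phenols carried as benzyl ethers.
The cut is possible because C3 bears a methoxy group and lies between the C4 ketone and the oxygen-bearing C2. This α-methoxy-β-oxy ketone array is what forms when the methanol oxonium ylide of a diazoketone adds to an aldehyde.
Forward, ring A (from 1-fluoro-3,5-dimethoxybenzene) and ring B (from 2-methoxyhydroquinone) are joined with methanol in a three-component step that forms no ring. Ring C is then closed by displacement of fluoride, and the benzyl groups are removed last.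
Both stereocentres come from the three-component step under a chiral phosphoric acid. The carbinol centre becomes C2 without its C–O bond being broken, and the 2,3-trans arrangement set there is also the thermodynamically preferred one.

Key step: step 5

Assumption: the sense of induction of the phosphoric acid in step 5 cannot be predicted with confidence. The acid is used as the enantiomer leading to the (2R,3R) adduct.

Step 1
Reactants: 1 1-fluoro-3,5-dimethoxybenzene
Product: 2 1-(2-fluoro-4,6-dimethoxyphenyl)ethan-1-one
Conditions: Ac2O, Sc(OTf)3 (5 mol %), MeNO2, 50 °C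
Reagents that add atoms: acetic anhydride, CC(=O)OC(C)=O
Why: Friedel–Crafts acylation of a doubly activated arene, in which the acylium ion should enter para to one methoxy group and ortho to the other at the carbon next to the small fluorine, in preference to the more crowded carbon between the two methoxy groups.

Step 2
Reactants: 2 1-(2-fluoro-4,6-dimethoxyphenyl)ethan-1-one
Product: 4 2-diazo-1-(2-fluoro-4,6-dimethoxyphenyl)ethan-1-one, via trifluoroacetyl diketone 3 (not isolated)
Conditions: LiN(SiMe3)2, THF, −78 °C; CF3CO2CH2CF3; then MsN3, Et3N, H2O, MeCN, rt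
Reagents that add atoms: methanesulfonyl azide, CS(=O)(=O)N=[N+]=[N-] (the two diazo nitrogens of 4); 2,2,2-trifluoroethyl trifluoroacetate, O=C(OCC(F)(F)F)C(F)(F)F (the trifluoroacetyl group of 3, lost again before 4)
Why: Danheiser detrifluoroacetylative diazo transfer, in which Claisen trifluoroacetylation of the lithium enolate activates the methyl carbon for diazo transfer from the sulfonyl azide and the trifluoroacetyl group then leaves as the N-sulfonyl amide, a sequence that is standard for aryl methyl ketones.

Step 3
Reactants: 5 2-methoxyhydroquinone (2-methoxybenzene-1,4-diol)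
Product: 6 1,4-bis(benzyloxy)-2-methoxybenzene
Conditions: BnBr, K2CO3, DMF, rt, under N2
Reagents that add atoms: benzyl bromide, BrCc1ccccc1
Why: Williamson etherification of both phenoxides with an unhindered benzylic bromide, giving ethers that should survive the formylation, carbenoid and carbonate steps and come off at the end under neutral conditions.

Step 4
Reactants: 6 1,4-bis(benzyloxy)-2-methoxybenzene
Product: 8 2,5-bis(benzyloxy)-4-methoxybenzaldehyde, via aryl iminium salt 7 (not isolated)
Conditions: POCl3, DMF, 0 to 60 °C; then H2O
Reagents that add atoms: N,N-dimethylformamide, CN(C)C=O (formyl carbon); water, O (carbonyl oxygen)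
Why: Vilsmeier–Haack formylation, in which the chloroiminium ion should attack the carbon para to the methoxy group and ortho to a benzyloxy group, the only site activated by two oxygen donors that is not flanked on both sides, just as 1,2,4-trimethoxybenzene is formylated to the 2,4,5-trisubstituted aldehyde.

Step 5
Reactants: 4 2-diazo-1-(2-fluoro-4,6-dimethoxyphenyl)ethan-1-one; 8 2,5-bis(benzyloxy)-4-methoxybenzaldehyde; 9 methanol
Product: 11 (2R,3R)-3-[2,5-bis(benzyloxy)-4-methoxyphenyl]-1-(2-fluoro-4,6-dimethoxyphenyl)-3-hydroxy-2-methoxypropan-1-one, via methanol oxonium ylide 10 (not isolated)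
Conditions: Rh2(OAc)4 (2 mol %), 3,3'-bis(2,4,6-triisopropylphenyl)-1,1'-binaphthyl-2,2'-diyl hydrogen phosphate (TRIP, 5 mol %, enantiomer chosen to give 11), 8 (1.5 equiv), MeOH (1.2 equiv), 3 Å MS, CH2Cl2, 0 °C; 4 added by syringe pump over 3 h
Reagents that add atoms: none
Why: Proposed new method: Rh2(OAc)4 should convert 4 with loss of N2 into an electrophilic rhodium carbenoid, methanol should add to it to give the protic oxonium ylide 10 (in equilibrium with its enol), and the phosphoric acid, hydrogen-bonded at once to the enol O–H and to the formyl oxygen of 8, should deliver the aldehyde to the ylide carbon before the 1,2-proton shift that would end in plain O–H insertion. The closest known reactions are the Rh2(OAc)4/chiral phosphoric acid three-component Mannich-type couplings of diazo carbonyl compounds (aryl diazoacetates and diazoacetophenones) with alcohols and imines and the aldol-type trapping of alcohol-derived oxonium ylides by electron-poor aryl aldehydes; what is new is the use of an acceptor-only diazoketone, methanol and an electron-rich benzaldehyde together under chiral-acid control. No ring is closed: the step forms the C2–C3 bond and the C2–OMe bond of the open chain (propanone numbering of 11). Both stereocentres arise in the one C–C bond-forming event inside the hydrogen-bonded assembly, the binaphthyl pocket of the acid choosing the face of the aldehyde (C3, R) and the face of the enol (C2, R, anti to the hydroxyl). The step needs chemoselectivity (aldehyde trapping ahead of proton shift, and capture of the carbenoid by methanol ahead of the neighbouring aryl methoxy oxygen) and facial control at the aldehyde; in the substrates the ortho fluorine is inert to the carbenoid, the ortho methoxy oxygen is a weak donor because it is conjugated with the aroyl group, the electron-rich aroyl group makes the enol a strong nucleophile, and the ortho benzyloxy group of 8 gives the acid a second point of contact. Keeping methanol and an excess of 8 in the flask while 4 is added slowly should hold the carbenoid concentration low and let both intermolecular events win.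

Step 6
Reactants: 11 (2R,3R)-3-[2,5-bis(benzyloxy)-4-methoxyphenyl]-1-(2-fluoro-4,6-dimethoxyphenyl)-3-hydroxy-2-methoxypropan-1-one
Product: 12 (2R,3R)-2-[2,5-bis(benzyloxy)-4-methoxyphenyl]-3,5,7-trimethoxy-2,3-dihydro-4H-chromen-4-one
Conditions: K2CO3, DMF, 40 °C, under argon
Reagents that add atoms: none
Why: Intramolecular SNAr (6-exo addition–elimination of the secondary alkoxide at the fluorine-bearing carbon through a Meisenheimer intermediate stabilised by the ortho ketone), the known way from β-hydroxy 2-fluorophenyl ketones to chroman-4-ones, in which the carbinol C–O bond is not broken so that its configuration becomes C2 unchanged and the trans arrangement at C3 is retained as the more stable one.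

Step 7
Reactants: 12 (2R,3R)-2-[2,5-bis(benzyloxy)-4-methoxyphenyl]-3,5,7-trimethoxy-2,3-dihydro-4H-chromen-4-one
Product: 13 (2R,3R)-2-(2,5-dihydroxy-4-methoxyphenyl)-3,5,7-trimethoxy-2,3-dihydro-4H-chromen-4-one (CNP0281794.1)
Conditions: H2 (1 atm), Pd/C (10 wt %), EtOAc, rt; filtration and concentration under argon
Reagents that add atoms: none
Why: Heterogeneous hydrogenolysis of the two aryl benzyl ethers, which should be cleaved much faster than the cyclic benzylic C2–O1 bond or the electron-rich aryl ketone reacts, as in the routine debenzylation of flavanones, and which touches no stereocentre.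

Compound list
1 | 1-fluoro-3,5-dimethoxybenzene | COc1cc(F)cc(OC)c1 | starting material
2 | 1-(2-fluoro-4,6-dimethoxyphenyl)ethan-1-one | CC(=O)c1c(F)cc(OC)cc1OC | intermediate
3 | 4,4,4-trifluoro-1-(2-fluoro-4,6-dimethoxyphenyl)butane-1,3-dione (formed as its lithium enolate) | COc1cc(F)c(C(=O)CC(=O)C(F)(F)F)c(OC)c1 | intermediate (not isolated)
4 | 2-diazo-1-(2-fluoro-4,6-dimethoxyphenyl)ethan-1-one | COc1cc(F)c(C(=O)C=[N+]=[N-])c(OC)c1 | intermediate
5 | 2-methoxyhydroquinone (2-methoxybenzene-1,4-diol) | COc1cc(O)ccc1O | starting material
6 | 1,4-bis(benzyloxy)-2-methoxybenzene | COc1cc(OCc2ccccc2)ccc1OCc1ccccc1 | intermediate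
7 | {[2,5-bis(benzyloxy)-4-methoxyphenyl]methylidene}dimethyliminium dichlorophosphate | COc1cc(OCc2ccccc2)c(C=[N+](C)C)cc1OCc1ccccc1.[O-]P(=O)(Cl)Cl | intermediate (not isolated)
8 | 2,5-bis(benzyloxy)-4-methoxybenzaldehyde | COc1cc(OCc2ccccc2)c(C=O)cc1OCc1ccccc1 | intermediate
9 | methanol | CO | starting material
10 | protic oxonium ylide from methanol and the carbenoid of 4, [2-(2-fluoro-4,6-dimethoxyphenyl)-2-oxoethyl](methyl)oxonium ylide, drawn as the zwitterion | C[OH+][CH-]C(=O)c1c(F)cc(OC)cc1OC | intermediate (not isolated)
11 | (2R,3R)-3-[2,5-bis(benzyloxy)-4-methoxyphenyl]-1-(2-fluoro-4,6-dimethoxyphenyl)-3-hydroxy-2-methoxypropan-1-one | O[C@H](c1cc(OCc2ccccc2)c(OC)cc1OCc1ccccc1)[C@@H](OC)C(=O)c1c(F)cc(OC)cc1OC | intermediate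
12 | (2R,3R)-2-[2,5-bis(benzyloxy)-4-methoxyphenyl]-3,5,7-trimethoxy-2,3-dihydro-4H-chromen-4-one | COc1cc(OC)c2c(c1)O[C@H](c1cc(OCc3ccccc3)c(OC)cc1OCc1ccccc1)[C@@H](OC)C2=O | intermediate
13 | (2R,3R)-2-(2,5-dihydroxy-4-methoxyphenyl)-3,5,7-trimethoxy-2,3-dihydro-4H-chromen-4-one | COc1cc(OC)c2c(c1)O[C@H](c1cc(O)c(OC)cc1O)[C@@H](OC)C2=O | target

Total step count: 7
Longest linear sequence: 5 steps (1 → 2 → 4 → 11 → 12 → 13; the ring B branch 5 → 6 → 8 → 11 → 12 → 13 is equally long)

Steps most likely to fail

Step 5. Several processes could divert the coupling: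
- The proton shift within the ylide may outrun addition to the electron-rich, poorly electrophilic aldehyde, so that only O–H insertion occurs.
- The carbenoid may be captured by the neighbouring aryl methoxy oxygen, followed by protonation and loss of the methyl group.
- Facial selection by the acid may be weak.
- The new, strongly activated benzylic carbinol may ionise under the acid.

The fallback separates the events and uses known reactions only. It sets out from 4, which with Rh2(OAc)4 in MeOH/CH2Cl2 at rt should give, by plain O–H insertion, 1-(2-fluoro-4,6-dimethoxyphenyl)-2-methoxyethan-1-one F1. Its lithium enolate (LiN(SiMe3)2, THF, −78 °C) should add to 8 to give 3-[2,5-bis(benzyloxy)-4-methoxyphenyl]-1-(2-fluoro-4,6-dimethoxyphenyl)-3-hydroxy-2-methoxypropan-1-one as a racemic mixture of diastereomers F2. Oxidation with Dess–Martin periodinane should give 1-[2,5-bis(benzyloxy)-4-methoxyphenyl]-3-(2-fluoro-4,6-dimethoxyphenyl)-2-methoxypropane-1,3-dione F3, whose central carbon epimerises freely. Noyori–Ikariya transfer hydrogenation with dynamic kinetic resolution (RuCl[(S,S)-TsDPEN](p-cymene), HCO2H/Et3N, CH2Cl2, rt) should reduce the less hindered ring B carbonyl to the (3R)-carbinol. By analogy with α-alkoxy β-keto esters the syn isomer is expected, (2S,3R)-3-[2,5-bis(benzyloxy)-4-methoxyphenyl]-1-(2-fluoro-4,6-dimethoxyphenyl)-3-hydroxy-2-methoxypropan-1-one F4. Under the carbonate conditions of step 6, F4 should close to the cis compound (2R,3S)-2-[2,5-bis(benzyloxy)-4-methoxyphenyl]-3,5,7-trimethoxy-2,3-dihydro-4H-chromen-4-one F5, which should epimerise at C3 in the same flask to the trans isomer. The fallback comes back to the route at 12.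

Step 6. The β-alkoxide may fragment by retro-aldol reaction, helped by the stability of the electron-rich aldehyde, or eliminate to the α-methoxychalcone. The substitution itself may be slow because the ketone is only a moderate activator in this electron-rich ring. The product may also lose configuration at C2 by ring opening through its C3 enolate. The fallback avoids a stoichiometric Brønsted base. It sets out from 11, which is silylated (TMSCl, imidazole, CH2Cl2, 0 °C) to (2R,3R)-3-[2,5-bis(benzyloxy)-4-methoxyphenyl]-1-(2-fluoro-4,6-dimethoxyphenyl)-2-methoxy-3-[(trimethylsilyl)oxy]propan-1-one F6. Catalytic fluoride (CsF, 10 mol %, DMF, rt) should then start a desilylative SNAr in which each ring closure releases the fluoride that frees the next alkoxide. The free alkoxide is thus present only in trace amounts. The fallback comes back to the route at 12.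

Step 7. The cyclic benzylic C2–O1 bond, activated by the ortho and para oxygens of ring B, may undergo hydrogenolysis alongside the benzyl ethers, opening ring C. The liberated methoxyhydroquinone may also oxidise in air to the quinone. The fallback replaces reduction by Lewis-acid debenzylation. It sets out from 12, which with BCl3 and pentamethylbenzene as cation scavenger in CH2Cl2 at −78 °C should lose both benzyl groups while the methyl ethers survive at that temperature. It comes back to the route at 13 and makes no new compound (F0).

Further compounds
F1 | step 5 | 1-(2-fluoro-4,6-dimethoxyphenyl)-2-methoxyethan-1-one | COCC(=O)c1c(F)cc(OC)cc1OC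
F2 | step 5 | 3-[2,5-bis(benzyloxy)-4-methoxyphenyl]-1-(2-fluoro-4,6-dimethoxyphenyl)-3-hydroxy-2-methoxypropan-1-one, racemic mixture of diastereomers | COC(C(O)c1cc(OCc2ccccc2)c(OC)cc1OCc1ccccc1)C(=O)c1c(F)cc(OC)cc1OC
F3 | step 5 | 1-[2,5-bis(benzyloxy)-4-methoxyphenyl]-3-(2-fluoro-4,6-dimethoxyphenyl)-2-methoxypropane-1,3-dione | COC(C(=O)c1cc(OCc2ccccc2)c(OC)cc1OCc1ccccc1)C(=O)c1c(F)cc(OC)cc1OC
F4 | step 5 | (2S,3R)-3-[2,5-bis(benzyloxy)-4-methoxyphenyl]-1-(2-fluoro-4,6-dimethoxyphenyl)-3-hydroxy-2-methoxypropan-1-one | O[C@H](c1cc(OCc2ccccc2)c(OC)cc1OCc1ccccc1)[C@H](OC)C(=O)c1c(F)cc(OC)cc1OC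
F5 | step 5 | (2R,3S)-2-[2,5-bis(benzyloxy)-4-methoxyphenyl]-3,5,7-trimethoxy-2,3-dihydro-4H-chromen-4-one | COc1cc(OC)c2c(c1)O[C@H](c1cc(OCc3ccccc3)c(OC)cc1OCc1ccccc1)[C@H](OC)C2=O
F6 | step 6 | (2R,3R)-3-[2,5-bis(benzyloxy)-4-methoxyphenyl]-1-(2-fluoro-4,6-dimethoxyphenyl)-2-methoxy-3-[(trimethylsilyl)oxy]propan-1-one | C[Si](C)(C)O[C@H](c1cc(OCc2ccccc2)c(OC)cc1OCc1ccccc1)[C@@H](OC)C(=O)c1c(F)cc(OC)cc1OC
F0 | step 7 | none | none
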